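**Retrosynthetic overview**
1. The target is genistein joined at C3' to C8 of apigenin and has no stereocentre. It is unmasked last by cleaving four methyl ethers, after a one-carbon unit (isoflavone C2) has closed ring C.
2. Feature used: isoflavone ring A (C4a, C5, C6, C7, C8, C8a) with the C4 carbonyl and benzylic C3 is a benzyl 2,4,6-trihydroxyphenyl ketone. This is an arylacetyl head plus three acetate units, and a mirror plane through C4a and C7 makes C5 and C8a equivalent.
3. Key disconnection: C4a–C5 (the same as C4a–C8a). This unfolds ring A to a methyl 8-aryl-3,5,7-trioxooctanoate (chain bond C6–C1).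
4. The chain comes from an N-methoxy-N-methyl arylacetamide and the dianion of 6-(2-oxopropyl)dioxinone. The dioxinone masks C1–C3 until it is opened thermally in methanol, and the C3'–C8'' biaryl bond is made earlier by Suzuki–Miyaura coupling.
5. Ring order: both flavone rings are bought, then isoflavone ring A (step 8), then isoflavone ring C (step 9).

Key step: step 8

Assumption: the SMILES defines no configuration at the C3'–C8'' biaryl axis, so no axial control is planned and the axis forms unselectively.

**Step 1**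
Reactants: 1 5,7,4'-trimethoxyflavone (apigenin trimethyl ether)
Product: 2 8-iodo-5,7,4'-trimethoxyflavone
Conditions: N-iodosuccinimide (1.05 equiv), CF3CO2H (cat.), MeCN/CH2Cl2, rt, dark
Reagents that add atoms: N-iodosuccinimide, O=C1CCC(=O)N1I
Why: Electrophilic aromatic iodination, which in fully O-alkylated 5,7-dioxygenated flavones should enter at C8 (para to 5-OMe, ortho to 7-OMe), because C6 is wedged between two methoxy groups and C3 and ring B are deactivated by the conjugated carbonyl.

**Step 2**
Reactants: 3 3-bromo-4-methoxyphenylacetic acid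
Product: 5 2-(3-bromo-4-methoxyphenyl)-N-methoxy-N-methylacetamide, via acyl imidazolide 4 (not isolated)
Conditions: 1,1'-carbonyldiimidazole, CH2Cl2, rt; MeNH(OMe)·HCl, rt
Reagents that add atoms: 1,1'-carbonyldiimidazole, O=C(n1ccnc1)n1ccnc1 (supplies only the imidazolyl group of 4); N,O-dimethylhydroxylamine hydrochloride, CNOC.Cl
Why: Amide formation by acyl substitution through the imidazolide, placed first because the N-methoxy-N-methylamide passes both palladium steps unchanged and later transfers the arylacetyl group only once, which saves an ester hydrolysis and a separate activation.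

**Step 3**
Reactants: 5 2-(3-bromo-4-methoxyphenyl)-N-methoxy-N-methylacetamide
Product: 6 N-methoxy-N-methyl-2-[4-methoxy-3-(4,4,5,5-tetramethyl-1,3,2-dioxaborolan-2-yl)phenyl]acetamide
Conditions: B2pin2, Pd(dppf)Cl2 (3 mol %), KOAc, 1,4-dioxane, 90 °C
Reagents that add atoms: bis(pinacolato)diboron, CC1(C)OB(OC1(C)C)B1OC(C)(C)C(C)(C)O1
Why: Miyaura borylation (oxidative addition of the aryl bromide, acetate-assisted transmetalation from B2pin2, reductive elimination) should give the pinacol boronate, and the weak base KOAc leaves the amide and its benzylic CH2 untouched.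

**Step 4**
Reactants: 2 8-iodo-5,7,4'-trimethoxyflavone; 6 N-methoxy-N-methyl-2-[4-methoxy-3-(4,4,5,5-tetramethyl-1,3,2-dioxaborolan-2-yl)phenyl]acetamide
Product: 7 N-methoxy-N-methyl-2-[4-methoxy-3-(5,7-dimethoxy-2-(4-methoxyphenyl)-4-oxo-4H-chromen-8-yl)phenyl]acetamide
Conditions: Pd(OAc)2 (3 mol %), SPhos (6 mol %), K3PO4, toluene/H2O, 90 °C
Reagents that add atoms: none
Why: Suzuki–Miyaura coupling in which the bulky electron-rich biarylphosphine copes with the three ortho substituents around the new C3'–C8'' bond, the boron sits on the ring with only one ortho oxygen because a flavon-8-yl boronate flanked by two oxygens would be prone to protodeboronation, and flavone and amide both tolerate aqueous K3PO4.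

**Step 5**
Reactants: 8 2,2,6-trimethyl-4H-1,3-dioxin-4-one
Product: 10 2,2-dimethyl-6-(2-oxopropyl)-4H-1,3-dioxin-4-one, via lithium dienolate 9 (not isolated)
Conditions: LiN(SiMe3)2 (1 equiv), THF, −78 °C; AcCl (0.5 equiv), −78 → −20 °C; 1 M HCl
Reagents that add atoms: LiN(SiMe3)2, [Li+].C[Si](C)(C)[N-][Si](C)(C)C (supplies only the lithium of 9); acetyl chloride, CC(=O)Cl
Why: Vinylogous crossed Claisen acylation, in which the C6 methyl group is deprotonated to dienolate 9, acid chlorides acylate it at the γ-carbon, and the enolate is used in twofold amount because product 10 is more acidic than 8.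

**Step 6**
Reactants: 10 2,2-dimethyl-6-(2-oxopropyl)-4H-1,3-dioxin-4-one; 7 N-methoxy-N-methyl-2-[4-methoxy-3-(5,7-dimethoxy-2-(4-methoxyphenyl)-4-oxo-4H-chromen-8-yl)phenyl]acetamide
Product: 12 6-{5-[4-methoxy-3-(5,7-dimethoxy-2-(4-methoxyphenyl)-4-oxo-4H-chromen-8-yl)phenyl]-2,4-dioxopentyl}-2,2-dimethyl-4H-1,3-dioxin-4-one, via dilithium dianion 11 (not isolated)
Conditions: 10 (3 equiv), LiN(i-Pr)2 (5.8 equiv), THF, −78 → −40 °C; 7 (1 equiv), −78 → −20 °C; 1 M HCl to pH 3
Reagents that add atoms: LiN(i-Pr)2, [Li+].CC(C)[N-]C(C)C (supplies only the lithium of 11)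
Why: γ-Acylation of a 1,3-dicarbonyl dianion (crossed Claisen condensation), in which the terminal carbanion of 11 is the more basic and more nucleophilic site and attacks the amide, the N-methoxy chelate holds the adduct until the acid quench so that neither over-addition nor proton exchange with the product occurs, the dioxinone keeps C1–C3 masked, and the slight deficit of LiN(i-Pr)2 spares flavone C3–H.

**Step 7**
Reactants: 12 6-{5-[4-methoxy-3-(5,7-dimethoxy-2-(4-methoxyphenyl)-4-oxo-4H-chromen-8-yl)phenyl]-2,4-dioxopentyl}-2,2-dimethyl-4H-1,3-dioxin-4-one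
Product: 14 methyl 8-[4-methoxy-3-(5,7-dimethoxy-2-(4-methoxyphenyl)-4-oxo-4H-chromen-8-yl)phenyl]-3,5,7-trioxooctanoate, via acylketene 13 (not isolated)
Conditions: MeOH (10 equiv), toluene, 110 °C, sealed tube; evaporate, use without chromatography
Reagents that add atoms: methanol, CO
Why: Thermal retro-hetero-Diels–Alder cleavage of the dioxinone expels acetone and gives acylketene 13, which methanol captures at the ketene carbon under neutral conditions, so the free chain is first exposed without any base that could fold it.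

**Step 8**
Reactants: 14 methyl 8-[4-methoxy-3-(5,7-dimethoxy-2-(4-methoxyphenyl)-4-oxo-4H-chromen-8-yl)phenyl]-3,5,7-trioxooctanoate
Product: 16 2-[4-methoxy-3-(5,7-dimethoxy-2-(4-methoxyphenyl)-4-oxo-4H-chromen-8-yl)phenyl]-1-(2,4,6-trihydroxyphenyl)ethanone, via acylcyclohexanetrione 15 (not isolated)
Conditions: Mg(OMe)2 (4 equiv), dry MeOH, argon, rt → 65 °C; cold 1 M HCl
Reagents that add atoms: none
Why: Mg(OMe)2 turns the chain into its magnesium enolates, of which the C5–C6–C7 β-diketonate is the most acidic and best chelating site; its central carbon C6 adds to ester carbon C1, methoxide leaves, and trione 15 enolises at once to the phloroglucinol, so the new C6–C1 bond becomes isoflavone C4a–C5 (identical with C4a–C8a). The closest known reaction type is the intramolecular Claisen (Dieckmann-type) cyclisation of 3,5,7-triketo esters, or of the 4-hydroxy-2-pyrones derived from them, to acylphloroglucinols under methoxide or hydroxide, the laboratory counterpart of the chalcone synthase folding. Ring A closes in the 6-exo-trig mode, the carbonyl oxygen of C1 staying outside the ring formed by C1 to C6, and no stereocentre is created. The step needs chemoselectivity among four foldings: Claisen C6 onto C1 (wanted), aldol C2 onto C7 (resorcylate), aldol of the benzylic C8 onto C3, and lactonisation of the C5 enol oxygen onto C1. The first should be favoured because C7 is locked in the chelated diketonate and flanked by the bulky arylmethyl group and so is a poor aldol acceptor, C8 is far less acidic than C2, C4 and C6 and is not ionised by this weak base, the β-keto ester end is the weaker acid and weaker ligand and in dry methoxide can be neither saponified nor exchanged so that C1 stays the most available carbonyl, and lactone formation is reversed by methoxide whereas aromatisation to the chelated o-acylphenolate is not. Regiochemistry does not arise, since 16 has a mirror plane through the acyl-bearing carbon and the carbon para to it.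

**Step 9**
Reactants: 16 2-[4-methoxy-3-(5,7-dimethoxy-2-(4-methoxyphenyl)-4-oxo-4H-chromen-8-yl)phenyl]-1-(2,4,6-trihydroxyphenyl)ethanone
Product: 18 5,7-dihydroxy-3-[4-methoxy-3-(5,7-dimethoxy-2-(4-methoxyphenyl)-4-oxo-4H-chromen-8-yl)phenyl]-4H-chromen-4-one, via enaminone 17 (not isolated)
Conditions: Me2NCH(OMe)2 (3 equiv), THF, 65 °C; then 1 M HCl, rt
Reagents that add atoms: N,N-dimethylformamide dimethyl acetal, COC(OC)N(C)C
Why: Aminomethylenation of the benzylic CH2 (activated by carbonyl and aryl) with the amide acetal gives enaminone 17, either of the two equivalent ortho hydroxyls then adds to the enamine carbon and dimethylamine is lost (addition–elimination, 6-endo-trig), which closes ring C, and any stray O-methylation of a phenol by the acetal would be undone in step 10.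

**Step 10**
Reactants: 18 5,7-dihydroxy-3-[4-methoxy-3-(5,7-dimethoxy-2-(4-methoxyphenyl)-4-oxo-4H-chromen-8-yl)phenyl]-4H-chromen-4-one
Product: 19 5,7-dihydroxy-3-[4-hydroxy-3-(5,7-dihydroxy-2-(4-hydroxyphenyl)-4-oxo-4H-chromen-8-yl)phenyl]-4H-chromen-4-one (CNP0142623.0)
Conditions: BBr3 (15 equiv), CH2Cl2, −78 °C → rt; ice/H2O
Reagents that add atoms: none
Why: Lewis-acid aryl methyl ether cleavage, in which BBr3 binds each ether oxygen and bromide removes the methyl group by SN2, both pyranones are inert, and the cold aprotic medium avoids the Wessely–Moser ring opening and reclosure that hot mineral acid could cause in the 8-aryl-5,7-dihydroxyflavone half.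

**Compound list**
1 | 5,7,4'-trimethoxyflavone (apigenin trimethyl ether) | COc1ccc(cc1)-c1cc(=O)c2c(OC)cc(OC)cc2o1 | starting material
2 | 8-iodo-5,7,4'-trimethoxyflavone | COc1ccc(cc1)-c1cc(=O)c2c(OC)cc(OC)c(I)c2o1 | intermediate
3 | 3-bromo-4-methoxyphenylacetic acid | COc1ccc(CC(=O)O)cc1Br | starting material
4 | 1-[(3-bromo-4-methoxyphenyl)acetyl]imidazole | COc1ccc(CC(=O)n2ccnc2)cc1Br | intermediate
5 | 2-(3-bromo-4-methoxyphenyl)-N-methoxy-N-methylacetamide | COc1ccc(CC(=O)N(C)OC)cc1Br | intermediate
6 | N-methoxy-N-methyl-2-[4-methoxy-3-(4,4,5,5-tetramethyl-1,3,2-dioxaborolan-2-yl)phenyl]acetamide | COc1ccc(CC(=O)N(C)OC)cc1B1OC(C)(C)C(C)(C)O1 | intermediate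
7 | N-methoxy-N-methyl-2-[4-methoxy-3-(5,7-dimethoxy-2-(4-methoxyphenyl)-4-oxo-4H-chromen-8-yl)phenyl]acetamide | CON(C)C(=O)Cc1ccc(OC)c(-c2c(OC)cc(OC)c3c(=O)cc(-c4ccc(OC)cc4)oc23)c1 | intermediate
8 | 2,2,6-trimethyl-4H-1,3-dioxin-4-one | CC1=CC(=O)OC(C)(C)O1 | starting material
9 | lithium 2,2-dimethyl-6-methylidene-6H-1,3-dioxin-4-olate (dienolate of 8) | [Li+].C=C1C=C([O-])OC(C)(C)O1 | intermediate
10 | 2,2-dimethyl-6-(2-oxopropyl)-4H-1,3-dioxin-4-one | CC(=O)CC1=CC(=O)OC(C)(C)O1 | intermediate
11 | dilithium dianion of 10 (deprotonated at the ring-side CH2 and at the terminal CH3) | [Li+].[Li+].C=C([O-])C=C1C=C([O-])OC(C)(C)O1 | intermediate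
12 | 6-{5-[4-methoxy-3-(5,7-dimethoxy-2-(4-methoxyphenyl)-4-oxo-4H-chromen-8-yl)phenyl]-2,4-dioxopentyl}-2,2-dimethyl-4H-1,3-dioxin-4-one | CC1(C)OC(=O)C=C(CC(=O)CC(=O)Cc2ccc(OC)c(-c3c(OC)cc(OC)c4c(=O)cc(-c5ccc(OC)cc5)oc34)c2)O1 | intermediate
13 | acylketene, 8-aryl-3,5,7-trioxooct-1-en-1-one (aryl as in 12) | O=C=CC(=O)CC(=O)CC(=O)Cc1ccc(OC)c(-c2c(OC)cc(OC)c3c(=O)cc(-c4ccc(OC)cc4)oc23)c1 | intermediate
14 | methyl 8-[4-methoxy-3-(5,7-dimethoxy-2-(4-methoxyphenyl)-4-oxo-4H-chromen-8-yl)phenyl]-3,5,7-trioxooctanoate | COC(=O)CC(=O)CC(=O)CC(=O)Cc1ccc(OC)c(-c2c(OC)cc(OC)c3c(=O)cc(-c4ccc(OC)cc4)oc23)c1 | intermediate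
15 | 2-(arylacetyl)cyclohexane-1,3,5-trione (aryl as in 14), keto tautomer of 16 | O=C(Cc1ccc(OC)c(-c2c(OC)cc(OC)c3c(=O)cc(-c4ccc(OC)cc4)oc23)c1)C1C(=O)CC(=O)CC1=O | intermediate
16 | 2-[4-methoxy-3-(5,7-dimethoxy-2-(4-methoxyphenyl)-4-oxo-4H-chromen-8-yl)phenyl]-1-(2,4,6-trihydroxyphenyl)ethanone | O=C(Cc1ccc(OC)c(-c2c(OC)cc(OC)c3c(=O)cc(-c4ccc(OC)cc4)oc23)c1)c1c(O)cc(O)cc1O | intermediate
17 | 3-(dimethylamino)-2-aryl-1-(2,4,6-trihydroxyphenyl)prop-2-en-1-one (aryl as in 16, alkene geometry undefined) | CN(C)C=C(C(=O)c1c(O)cc(O)cc1O)c1ccc(OC)c(-c2c(OC)cc(OC)c3c(=O)cc(-c4ccc(OC)cc4)oc23)c1 | intermediate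
18 | 5,7-dihydroxy-3-[4-methoxy-3-(5,7-dimethoxy-2-(4-methoxyphenyl)-4-oxo-4H-chromen-8-yl)phenyl]-4H-chromen-4-one | O=c1c(-c2ccc(OC)c(-c3c(OC)cc(OC)c4c(=O)cc(-c5ccc(OC)cc5)oc34)c2)coc2cc(O)cc(O)c12 | intermediate
19 | 5,7-dihydroxy-3-[4-hydroxy-3-(5,7-dihydroxy-2-(4-hydroxyphenyl)-4-oxo-4H-chromen-8-yl)phenyl]-4H-chromen-4-one (CNP0142623.0) | O=c1c(-c2ccc(O)c(-c3c(O)cc(O)c4c(=O)cc(-c5ccc(O)cc5)oc34)c2)coc2cc(O)cc(O)c12 | target

**Step count**
Total step count: 10.
Longest linear sequence: 8 steps (steps 2, 3, 4, 6, 7, 8, 9, 10, starting from 3).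

**Steps most likely to fail**

*Step 8.* The chain may fold by aldol addition (C2 onto C7, or the benzylic C8 onto C3) faster than by the Claisen mode. Such chains readily do this under mild bases. Long heating in methoxide may also begin to open the flavone pyranone. The fallback sets out from 7 and comes back at 16. It gives up the folding and attaches a ready-made ring A by Friedel–Crafts acylation. Amide 7 is hydrolysed (6 M HCl, 1,4-dioxane, reflux; the flavone and its ethers are stable to aqueous acid) to [4-methoxy-3-(5,7-dimethoxy-2-(4-methoxyphenyl)-4-oxo-4H-chromen-8-yl)phenyl]acetic acid F1. This acid acylates an excess of anhydrous phloroglucinol in BF3·OEt2 at 80 °C to give 16.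

*Step 6.* Proton transfer from the benzylic CH2 of 7 to the strongly basic dianion may compete with acyl transfer, which would return 7. The dianion may also add to the flavone pyranone. The fallback sets out from 7 and from dienolate 9 and comes back at 12. It replaces the hard dianion by a soft magnesium enolate.
- The acid F1, obtained from 7 as above, is converted with (COCl)2 and catalytic DMF in CH2Cl2 into the arylacetyl chloride F2.
- Dienolate 9 is acylated with allyl malonyl chloride to give allyl 4-(2,2-dimethyl-4-oxo-4H-1,3-dioxin-6-yl)-3-oxobutanoate F3.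
- MgCl2 and pyridine in CH2Cl2 at 0 °C enolise F3 between its ketone and ester, and this carbon is acylated by F2 to give the C-acylated allyl keto ester F4.
- Pd(PPh3)4 and morpholine then remove the allyl group, and the β-keto acid loses CO2 to give 12.

*Step 7.* At 110 °C the liberated chain may cyclise prematurely. The ketene may also be captured internally by the C5 enol oxygen instead of by methanol. The keto–enol mixture cannot be purified. The fallback sets out from 12 and comes back at 14. It makes the internal capture the intended reaction. Heating 12 in toluene without alcohol should give the stable, purifiable 4-hydroxy-6-(3-aryl-2-oxopropyl)-2H-pyran-2-one F5. Mg(OMe)2 in methanol opens its lactone to 14 in the flask of step 8, where 14 folds on to 16.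

**Further compounds**
F1 | step 8 | [4-methoxy-3-(5,7-dimethoxy-2-(4-methoxyphenyl)-4-oxo-4H-chromen-8-yl)phenyl]acetic acid | OC(=O)Cc1ccc(OC)c(-c2c(OC)cc(OC)c3c(=O)cc(-c4ccc(OC)cc4)oc23)c1
F2 | step 6 | [4-methoxy-3-(5,7-dimethoxy-2-(4-methoxyphenyl)-4-oxo-4H-chromen-8-yl)phenyl]acetyl chloride | ClC(=O)Cc1ccc(OC)c(-c2c(OC)cc(OC)c3c(=O)cc(-c4ccc(OC)cc4)oc23)c1
F3 | step 6 | allyl 4-(2,2-dimethyl-4-oxo-4H-1,3-dioxin-6-yl)-3-oxobutanoate | C=CCOC(=O)CC(=O)CC1=CC(=O)OC(C)(C)O1
F4 | step 6 | allyl 2-{[4-methoxy-3-(5,7-dimethoxy-2-(4-methoxyphenyl)-4-oxo-4H-chromen-8-yl)phenyl]acetyl}-4-(2,2-dimethyl-4-oxo-4H-1,3-dioxin-6-yl)-3-oxobutanoate | C=CCOC(=O)C(C(=O)CC1=CC(=O)OC(C)(C)O1)C(=O)Cc1ccc(OC)c(-c2c(OC)cc(OC)c3c(=O)cc(-c4ccc(OC)cc4)oc23)c1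
F5 | step 7 | 4-hydroxy-6-{3-[4-methoxy-3-(5,7-dimethoxy-2-(4-methoxyphenyl)-4-oxo-4H-chromen-8-yl)phenyl]-2-oxopropyl}-2H-pyran-2-one | O=c1cc(O)cc(CC(=O)Cc2ccc(OC)c(-c3c(OC)cc(OC)c4c(=O)cc(-c5ccc(OC)cc5)oc34)c2)o1
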